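**Retrosynthetic overview**
1. Feature used: on rings A and A'' the C5 and C5'' hydroxyls lie peri to the C4/C4'' ketones and flank the C6–C6'' bond. Without them the biaryl has only two ortho oxygens (O7, O7''), and each acyl-bearing carbon (C4a, C4a'') has a single ortho oxygen (the future O1). Coupling and ring C closure then become unambiguous.
2. Disconnection 1 (last): C5–O and C5''–O, by twofold ketone-directed C–H oxygenation of the 5,5''-dideoxy tetraacetate 12, followed by acidic removal of the acetates.
3. Disconnection 2: C2–C1' and C2''–C1''' (rings B and both stereocentres), by twofold enantioselective conjugate arylation of bichromone 10. This is preferred to closing a bis-chalcone, whose oxa-Michael step is reversible and weakly enantioselective without extra activation.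
4. Disconnection 3: rings C from bis(ortho-hydroxyacetophenone) 5 and a one-carbon amide acetal; acetyl groups by Friedel–Crafts acylation; C6–C6'' bond by homocoupling of bromide 1.
5. Order of rings: rings A/A'' are bought and joined first, both rings C are closed next, and both rings B are attached last.

Key step: step 7

Remark 1: the target SMILES fixes only C2 and C2'' (both S). The C6–C6'' axis, hindered once it carries four ortho oxygens, has no descriptor, so it is not controlled and both rotamers count as the target.
Remark 2: the sense of induction in step 6 is carried over from the same catalyst with cyclic enones, where the (S)-ligand leads to the R-type adduct, hence the (R)-ligand here. If a test on 7-acetoxychromone shows the opposite sense, the (S)-ligand is used.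

**Step 1**
Reactants: 1 1-bromo-2,4-dimethoxybenzene (two molecules)
Product: 2 2,2',4,4'-tetramethoxybiphenyl
Conditions: NiCl2(PPh3)2 (10 mol %), Zn dust, Et4NI, THF, 50 °C
Reagents that add atoms: none
Why: Nickel-catalysed reductive homocoupling of an aryl bromide (Ullmann-type, zerovalent nickel regenerated by Zn) tolerates one ortho methoxy group and makes the future C6–C6'' bond while each ring has only one ortho substituent beside it.

**Step 2**
Reactants: 2 2,2',4,4'-tetramethoxybiphenyl; 3 acetyl chloride
Product: 5 bis-phenol diketone 5,5'-diacetyl-4,4'-dihydroxy-2,2'-dimethoxybiphenyl, via tetramethoxy diketone 4 (not isolated)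
Conditions: AcCl, AlCl3 (excess), CH2Cl2, 0 °C to reflux; aq. HCl work-up
Reagents that add atoms: acetyl chloride (3), CC(=O)Cl
Why: Friedel–Crafts acylation should go to C5/C5', which are para to the 2-methoxy and ortho to the 4-methoxy group while C3 is shielded between two methoxy groups, and excess AlCl3 chelated between each new ketone and its neighbouring 4-methoxy group then cleaves only that ether, as is usual for ortho-methoxy aryl ketones.

**Step 3**
Reactants: 5 5,5'-diacetyl-4,4'-dihydroxy-2,2'-dimethoxybiphenyl; 6 N,N-dimethylformamide dimethyl acetal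
Product: 8 7,7'-dimethoxy-6,6'-bichromone, via bis-enaminone 7 (not isolated)
Conditions: Me2NCH(OMe)2, toluene, 100 °C; concentrate; conc. HCl, CH2Cl2, 40 °C
Reagents that add atoms: N,N-dimethylformamide dimethyl acetal (6), COC(OC)N(C)C
Why: Enaminone condensation of the methyl ketones followed by acid-induced addition–elimination of the phenol at the β-carbon (6-endo closure, loss of Me2NH) is the standard chromone synthesis, and because each acyl group has one ortho hydroxyl and one ortho C–H, both rings C can close only to the 6,6'-linked isomer.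

**Step 4**
Reactants: 8 7,7'-dimethoxy-6,6'-bichromone
Product: 9 7,7'-dihydroxy-6,6'-bichromone
Conditions: BBr3, CH2Cl2, −78 °C to rt; H2O
Reagents that add atoms: none
Why: Lewis acid-mediated aryl methyl ether cleavage is placed at the achiral, non-enolisable chromone stage, where no stereocentre can be lost and ring C cannot open.

**Step 5**
Reactants: 9 7,7'-dihydroxy-6,6'-bichromone
Product: 10 7,7'-diacetoxy-6,6'-bichromone
Conditions: Ac2O, pyridine, rt
Reagents that add atoms: acetic anhydride, CC(=O)OC(C)=O
Why: Simple O-acylation installs the group that lowers the electron density of ring A, withstands acidic media and can later be taken off without base.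

**Step 6**
Reactants: 10 7,7'-diacetoxy-6,6'-bichromone; 11 4-acetoxyphenylboronic acid (4 equiv)
Product: 12 (2S,2''S)-7,7'',4',4'''-tetraacetoxy-6,6''-biflavanone
Conditions: Pd(OCOCF3)2 (10 mol %), (R)-t-BuPyOx [(R)-4-tert-butyl-2-(2-pyridyl)oxazoline] (12 mol %), NH4PF6, H2O, ClCH2CH2Cl, 60 °C
Reagents that add atoms: 4-acetoxyphenylboronic acid (11), CC(=O)Oc1ccc(B(O)O)cc1
Why: Enantioselective conjugate addition of an arylboronic acid to a chromone with a cationic divalent palladium pyridine-oxazoline catalyst (transmetalation, face-selective carbopalladation of C2=C3, protonolysis of the palladium enolate) runs without base so all acetates stay, the tert-butyl group of the (R)-ligand blocks one face so that C2 and C2'' should both become S, and since the two additions are independent the minor sense ends mainly in the (2R,2''S) diastereomer, which is removed by crystallisation or chromatography.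

**Step 7**
Reactants: 12 (2S,2''S)-7,7'',4',4'''-tetraacetoxy-6,6''-biflavanone
Product: 14 (2S,2''S)-7,7'',4',4'''-tetraacetoxy-5,5''-dihydroxy-6,6''-biflavanone, via bis(trifluoroacetate) 13 (not isolated)
Conditions: [RuCl2(p-cymene)]2 (10 mol %), PhI(OCOCF3)2 (4 equiv, in portions), CF3CO2H/(CF3CO)2O, 80 °C; then H2O, THF, rt
Reagents that add atoms: [bis(trifluoroacetoxy)iodo]benzene, O=C(OI(OC(=O)C(F)(F)F)c1ccccc1)C(F)(F)F
Why: In CF3CO2H the dimer [RuCl2(p-cymene)]2 gives an electrophilic divalent ruthenium trifluoroacetate that binds the C4 ketone oxygen and, by carboxylate-assisted deprotonation, metalates C5–H to a five-membered ruthenacycle (Ru–O=C4–C4a–C5); PhI(OCOCF3)2 raises it to tetravalent ruthenium, C–O reductive elimination delivers the C5 trifluoroacetate, the second half reacts likewise to give 13, and its two very labile aryl trifluoroacetates fall off in water. The closest known reaction type is this same ketone-directed ortho C–H oxygenation of aryl alkyl ketones, chromones and flavones with the same catalyst, oxidant and solvent pair, used here twice in one molecule. No ring is closed and no stereocentre is formed, so the only stereochemical task is to leave C2 and C2'' untouched, which is helped by the absence of base and by the 4'-acetoxyphenyl groups, which give little support to ionisation of the benzylic C2–O1 bond. The selectivity needed is C5 over C8 and over the ring B positions: a metal held by the C4 oxygen can reach only the two positions ortho to C4a, one of them (C8a) already carries O1, and C8 and ring B have no directing group in range and are deactivated by their acetates. (CF3CO)2O keeps the medium dry so that each new oxygen stays masked as an electron-poor ester and is not oxidised further, and any acetate/trifluoroacetate exchange is harmless because step 8 removes all acyl groups. The twisted neighbouring ring crowds C5–H, most of all in the second oxygenation, and this is where the risk of the route sits.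

**Step 8**
Reactants: 14 (2S,2''S)-7,7'',4',4'''-tetraacetoxy-5,5''-dihydroxy-6,6''-biflavanone
Product: 15 succedaneaflavanone, (2S,2''S)-5,5'',7,7'',4',4'''-hexahydroxy-6,6''-biflavanone
Conditions: HCl (1.25 M in MeOH), CH2Cl2, 0 °C to rt
Reagents that add atoms: none
Why: Acid-catalysed transesterification (methanolysis) of the four aryl acetates avoids phenoxide and enolate formation, the two triggers of retro-oxa-Michael opening of ring C and loss of configuration at C2/C2'', and the C5/C5'' hydroxyls hydrogen-bonded to the ketones further favour the closed flavanone.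

**Compound list**
1 | 1-bromo-2,4-dimethoxybenzene | COc1ccc(Br)c(OC)c1 | starting material
2 | 2,2',4,4'-tetramethoxybiphenyl | COc1ccc(-c2ccc(OC)cc2OC)c(OC)c1 | intermediate
3 | acetyl chloride | CC(=O)Cl | starting material
4 | 5,5'-diacetyl-2,2',4,4'-tetramethoxybiphenyl (not isolated) | COc1cc(OC)c(C(C)=O)cc1-c1cc(C(C)=O)c(OC)cc1OC | intermediate
5 | 5,5'-diacetyl-4,4'-dihydroxy-2,2'-dimethoxybiphenyl | COc1cc(O)c(C(C)=O)cc1-c1cc(C(C)=O)c(O)cc1OC | intermediate
6 | N,N-dimethylformamide dimethyl acetal | COC(OC)N(C)C | starting material
7 | 5,5'-bis[(E)-3-(dimethylamino)acryloyl]-4,4'-dihydroxy-2,2'-dimethoxybiphenyl (not isolated) | COc1cc(O)c(C(=O)/C=C/N(C)C)cc1-c1cc(C(=O)/C=C/N(C)C)c(O)cc1OC | intermediate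
8 | 7,7'-dimethoxy-6,6'-bichromone | COc1cc2occc(=O)c2cc1-c1cc2c(=O)ccoc2cc1OC | intermediate
9 | 7,7'-dihydroxy-6,6'-bichromone | Oc1cc2occc(=O)c2cc1-c1cc2c(=O)ccoc2cc1O | intermediate
10 | 7,7'-diacetoxy-6,6'-bichromone | CC(=O)Oc1cc2occc(=O)c2cc1-c1cc2c(=O)ccoc2cc1OC(C)=O | intermediate
11 | 4-acetoxyphenylboronic acid | CC(=O)Oc1ccc(B(O)O)cc1 | starting material
12 | (2S,2''S)-7,7'',4',4'''-tetraacetoxy-6,6''-biflavanone | O=C1C[C@@H](c2ccc(OC(C)=O)cc2)Oc2cc(OC(C)=O)c(-c3c(OC(C)=O)cc4c(c3)C(=O)C[C@@H](c3ccc(OC(C)=O)cc3)O4)cc21 | intermediate
13 | (2S,2''S)-7,7'',4',4'''-tetraacetoxy-5,5''-bis(trifluoroacetoxy)-6,6''-biflavanone (not isolated) | O=C1C[C@@H](c2ccc(OC(C)=O)cc2)Oc2cc(OC(C)=O)c(-c3c(OC(C)=O)cc4c(c3OC(=O)C(F)(F)F)C(=O)C[C@@H](c3ccc(OC(C)=O)cc3)O4)c(OC(=O)C(F)(F)F)c21 | intermediate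
14 | (2S,2''S)-7,7'',4',4'''-tetraacetoxy-5,5''-dihydroxy-6,6''-biflavanone (tetra-O-acetylsuccedaneaflavanone) | O=C1C[C@@H](c2ccc(OC(C)=O)cc2)Oc2cc(OC(C)=O)c(-c3c(OC(C)=O)cc4c(c3O)C(=O)C[C@@H](c3ccc(OC(C)=O)cc3)O4)c(O)c21 | intermediate
15 | succedaneaflavanone, (2S,2''S)-6,6''-binaringenin | O=C1C[C@@H](c2ccc(O)cc2)Oc2cc(O)c(-c3c(O)cc4c(c3O)C(=O)C[C@@H](c3ccc(O)cc3)O4)c(O)c21 | target

Total step count: 8. Longest linear sequence: 8 steps (1 to 15).

**Steps most likely to fail**

**Step 7.**
- Metalation of the crowded C5–H beside the twisted biaryl may be slow, above all for the second oxygenation.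
- The trivalent iodine oxidant may attack the enol of the C4 ketone, causing dehydrogenation or an aryl shift in ring C.
- Hot acid may open ring C reversibly and erode the configuration at C2.

The fallback moves the same C–H oxygenation ahead of the stereocentres, onto a substrate with neither an enolisable C3 nor a stereocentre, so that it tolerates forcing. It sets out from 10. [RuCl2(p-cymene)]2 and PhI(OCOCF3)2 in CF3CO2H/(CF3CO)2O at up to 120 °C should give 7,7'-diacetoxy-5,5'-bis(trifluoroacetoxy)-6,6'-bichromone F1 (not isolated). Water then gives 7,7'-diacetoxy-5,5'-dihydroxy-6,6'-bichromone F2. Ac2O, pyridine and DMAP give 5,5',7,7'-tetraacetoxy-6,6'-bichromone F3. Twofold arylation with 11 under the conditions of step 6 gives succedaneaflavanone hexaacetate F4. Methanolysis as in step 8 comes back to the route at 15.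

**Step 6.**
- The second arylation may stay incomplete.
- The boronic acid may be lost by protodeboronation.
- Limited facial selectivity would show up, in a twofold reaction, as a diastereomer that is hard to remove.

The fallback changes the metal, the mechanism and the protecting-group plan. It sets out from 9. BnBr and K2CO3 in DMF give 7,7'-bis(benzyloxy)-6,6'-bichromone F5. Hayashi–Miyaura 1,4-addition of 4-(benzyloxy)phenylboronic acid follows, with monovalent rhodium from [RhCl(C2H4)2]2 and a chiral 2,5-diphenylbicyclo[2.2.2]octa-2,5-diene (the enantiomer that leads to 2S), K3PO4, toluene/H2O. This should give (2S,2''S)-7,7'',4',4'''-tetrakis(benzyloxy)-6,6''-biflavanone F6, which can be purified by crystallisation. Neutral hydrogenolysis (H2, Pd/C, EtOAc) gives (2S,2''S)-7,7'',4',4'''-tetrahydroxy-6,6''-biflavanone F7. Ac2O in pyridine at 0 °C comes back to the route at 12.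

**Step 8.**
- The two acetates beside the axis may cleave slowly.
- The long exposure to acid that results could let C2 epimerise through reversible opening of ring C once the 4'-hydroxyls are free.

The fallback replaces acid catalysis by biocatalysis at neutral pH. It sets out from 14. Immobilised Candida antarctica lipase B with n-butanol in THF at 40 °C transfers the acetyl groups to butanol and comes back to the route at 15.

**Further compounds**
F1 | step 7 | 7,7'-diacetoxy-5,5'-bis(trifluoroacetoxy)-6,6'-bichromone | CC(=O)Oc1cc2occc(=O)c2c(OC(=O)C(F)(F)F)c1-c1c(OC(C)=O)cc2occc(=O)c2c1OC(=O)C(F)(F)F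
F2 | step 7 | 7,7'-diacetoxy-5,5'-dihydroxy-6,6'-bichromone | CC(=O)Oc1cc2occc(=O)c2c(O)c1-c1c(OC(C)=O)cc2occc(=O)c2c1O
F3 | step 7 | 5,5',7,7'-tetraacetoxy-6,6'-bichromone | CC(=O)Oc1cc2occc(=O)c2c(OC(C)=O)c1-c1c(OC(C)=O)cc2occc(=O)c2c1OC(C)=O
F4 | step 7 | succedaneaflavanone hexaacetate, (2S,2''S) | O=C1C[C@@H](c2ccc(OC(C)=O)cc2)Oc2cc(OC(C)=O)c(-c3c(OC(C)=O)cc4c(c3OC(C)=O)C(=O)C[C@@H](c3ccc(OC(C)=O)cc3)O4)c(OC(C)=O)c21
F5 | step 6 | 7,7'-bis(benzyloxy)-6,6'-bichromone | O=c1ccoc2cc(OCc3ccccc3)c(-c3cc4c(=O)ccoc4cc3OCc3ccccc3)cc12
F6 | step 6 | (2S,2''S)-7,7'',4',4'''-tetrakis(benzyloxy)-6,6''-biflavanone | O=C1C[C@@H](c2ccc(OCc3ccccc3)cc2)Oc2cc(OCc3ccccc3)c(-c3c(OCc4ccccc4)cc4c(c3)C(=O)C[C@@H](c3ccc(OCc5ccccc5)cc3)O4)cc21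
F7 | step 6 | (2S,2''S)-7,7'',4',4'''-tetrahydroxy-6,6''-biflavanone | O=C1C[C@@H](c2ccc(O)cc2)Oc2cc(O)c(-c3c(O)cc4c(c3)C(=O)C[C@@H](c3ccc(O)cc3)O4)cc21
F0 | step 8 | none | none
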